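**Strategy.** The sulfated ring (C1′–C6′) is closed last, across C4′–C5′: the lithium enolate of an ethyl ketone (C5′, beside the latent C6′ carbonyl) opens a terminal 1,2-cyclic sulfate that spans C3′ and C4′. One operation thus forms the six-membered ring and leaves the expelled sulfate as the C3′ monoester next to the C4′ methylene, with the quaternary C1′ blocking any other enolisation. The precursor is an acyclic silyloxy keto cyclic sulfate built from (R)-glycerate acetonide. The diol ring is closed earlier by the analogous tosylate displacement, and the polyene is assembled by Stille couplings and two Wittig reactions (C15 + C10 + C15).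

Key step: step 14

Remark: carotenoid numbering is used (per end ring C1 = CMe2, C2 and C3 = oxygenated carbons, C4 = CH2, C5 = methyl-bearing sp2 carbon, C6 = chain-bearing carbon; primed numbers = sulfated half); sulfate monoesters are carried as salts (Bu4N+, inner salt, Na+) and the free hydrogen sulfate is released only in the last work-up.

Step 1
Reactants: 1 isobutyronitrile; 2 methyl (4R)-2,2-dimethyl-1,3-dioxolane-4-carboxylate
Product: 3 3-[(4R)-2,2-dimethyl-1,3-dioxolan-4-yl]-2,2-dimethyl-3-oxopropanenitrile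
Conditions: LiN(iPr)2, THF, −78 °C; then 2, −78 °C; AcOH quench at −78 °C
Reagents that add atoms: none
Why: Claisen-type acylation of the lithiated nitrile by the ester builds the C1–C2 bond and the quaternary C1, and the cold acidic quench should keep the α-alkoxy stereocentre taken from 2 (future C3) from epimerising.

Step 2
Reactants: 3 3-[(4R)-2,2-dimethyl-1,3-dioxolan-4-yl]-2,2-dimethyl-3-oxopropanenitrile
Product: 4 (3R)-3-[(4R)-2,2-dimethyl-1,3-dioxolan-4-yl]-3-hydroxy-2,2-dimethylpropanenitrile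
Conditions: K[HB(sBu)3], THF, −78 °C; H2O work-up
Reagents that add atoms: none
Why: Felkin–Anh-controlled (polar model) reduction of an α-alkoxy ketone, in which the bulky borohydride attacks anti to the dioxolane C–O bond, should set the (R) carbinol (future C2) syn to the ring oxygen, which is the trans C2/C3 relationship of both end rings.

Step 3
Reactants: 4 (3R)-3-[(4R)-2,2-dimethyl-1,3-dioxolan-4-yl]-3-hydroxy-2,2-dimethylpropanenitrile
Product: 5 (3R)-3-[(tert-butyldimethylsilyl)oxy]-3-[(4R)-2,2-dimethyl-1,3-dioxolan-4-yl]-2,2-dimethylpropanenitrile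
Conditions: TBSOTf, 2,6-lutidine, CH2Cl2, 0 °C to rt
Reagents that add atoms: tert-butyldimethylsilyl triflate CC(C)(C)[Si](C)(C)OS(=O)(=O)C(F)(F)F
Why: Silylation with the silyl triflate is the standard way to protect a hindered neopentyl-type secondary alcohol and touches no stereocentre.

Step 4
Reactants: 5 (3R)-3-[(tert-butyldimethylsilyl)oxy]-3-[(4R)-2,2-dimethyl-1,3-dioxolan-4-yl]-2,2-dimethylpropanenitrile
Product: 8 (5R,6R)-5-[(tert-butyldimethylsilyl)oxy]-6,7-dihydroxy-4,4-dimethylheptan-3-one, via ketimine 6 (not isolated), via ketone acetonide 7 (not isolated)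
Conditions: EtLi, Et2O, −78 to 0 °C; then AcOH/H2O/THF (3:1:1), 45 °C
Reagents that add atoms: ethyllithium [Li]CC; water O
Why: Organolithium addition to a nitrile without α-hydrogens stops at the N-lithio ketimine, and one acidic aqueous work-up should hydrolyse the imine to the ethyl ketone and cleave the terminal acetonide while the hindered silyl ether survives.

Step 5
Reactants: 8 (5R,6R)-5-[(tert-butyldimethylsilyl)oxy]-6,7-dihydroxy-4,4-dimethylheptan-3-one
Product: 9 (2R,3R)-3-[(tert-butyldimethylsilyl)oxy]-2-hydroxy-4,4-dimethyl-5-oxoheptyl 4-methylbenzenesulfonate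
Conditions: TsCl, Et3N, Bu2SnO (2 mol%), CH2Cl2, 0 °C to rt
Reagents that add atoms: p-toluenesulfonyl chloride Cc1ccc(cc1)S(=O)(=O)Cl
Why: Tin-acetal-catalysed sulfonylation is selective for the primary hydroxyl of a terminal 1,2-diol.

Step 6
Reactants: 9 (2R,3R)-3-[(tert-butyldimethylsilyl)oxy]-2-hydroxy-4,4-dimethyl-5-oxoheptyl 4-methylbenzenesulfonate
Product: 10 (2R,3R)-2,3-bis[(tert-butyldimethylsilyl)oxy]-4,4-dimethyl-5-oxoheptyl 4-methylbenzenesulfonate
Conditions: TBSOTf, 2,6-lutidine, CH2Cl2, −78 to 0 °C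
Reagents that add atoms: tert-butyldimethylsilyl triflate CC(C)(C)[Si](C)(C)OS(=O)(=O)C(F)(F)F
Why: Silyl triflate protection of the remaining secondary alcohol under non-nucleophilic base avoids epoxide formation from the neighbouring tosylate.

Step 7
Reactants: 10 (2R,3R)-2,3-bis[(tert-butyldimethylsilyl)oxy]-4,4-dimethyl-5-oxoheptyl 4-methylbenzenesulfonate
Product: 11 (3R,4R)-3,4-bis[(tert-butyldimethylsilyl)oxy]-2,2,6-trimethylcyclohexan-1-one (both C6 epimers)
Conditions: LiN(SiMe3)2, THF/DMPU, −78 °C to rt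
Reagents that add atoms: none
Why: Intramolecular enolate alkylation in the 6-(enolendo)-exo-tet mode closes the diol ring, since only the ethyl side of the ketone can enolise (C1 is quaternary) and the new methyl-bearing centre is erased in step 8.

Step 8
Reactants: 11 (3R,4R)-3,4-bis[(tert-butyldimethylsilyl)oxy]-2,2,6-trimethylcyclohexan-1-one
Product: 12 (4R,5R)-4,5-bis[(tert-butyldimethylsilyl)oxy]-2,6,6-trimethylcyclohex-1-en-1-yl trifluoromethanesulfonate
Conditions: KN(SiMe3)2, PhNTf2, THF, −78 to 0 °C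
Reagents that add atoms: N-phenylbis(trifluoromethanesulfonimide) FC(F)(F)S(=O)(=O)N(c1ccccc1)S(=O)(=O)C(F)(F)F
Why: Regiospecific enol triflate formation, because the ketone has a single α-hydrogen, gives the tetrasubstituted C5=C6 double bond with a coupling handle at C6.

Step 9
Reactants: 13 (E)-3-methylpent-2-en-4-yn-1-ol
Product: 14 (2E,4E)-3-methyl-5-(tributylstannyl)penta-2,4-dien-1-ol
Conditions: Bu3SnH, PdCl2(PPh3)2 (2 mol%), THF, 0 °C to rt
Reagents that add atoms: tributyltin hydride CCCC[SnH](CCCC)CCCC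
Why: Palladium-catalysed syn-hydrostannylation of the terminal alkyne should place tin on the terminal carbon and give the (E)-vinylstannane, leaving the existing (E)-alkene untouched.

Step 10
Reactants: 12 (4R,5R)-4,5-bis[(tert-butyldimethylsilyl)oxy]-2,6,6-trimethylcyclohex-1-en-1-yl trifluoromethanesulfonate; 14 (2E,4E)-3-methyl-5-(tributylstannyl)penta-2,4-dien-1-ol
Product: 15 (2E,4E)-5-[(4R,5R)-4,5-bis[(tert-butyldimethylsilyl)oxy]-2,6,6-trimethylcyclohex-1-en-1-yl]-3-methylpenta-2,4-dien-1-ol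
Conditions: Pd2(dba)3 (2.5 mol%), AsPh3 (20 mol%), NMP, 60 °C
Reagents that add atoms: none
Why: Stille coupling of a hindered cyclohexenyl triflate with an alkenylstannane, accelerated by the arsine ligand, forms the C6–C7 bond with retention of both alkene geometries.

Step 11
Reactants: 15 (2E,4E)-5-[(4R,5R)-4,5-bis[(tert-butyldimethylsilyl)oxy]-2,6,6-trimethylcyclohex-1-en-1-yl]-3-methylpenta-2,4-dien-1-ol
Product: 16 [(2E,4E)-5-[(4R,5R)-4,5-bis[(tert-butyldimethylsilyl)oxy]-2,6,6-trimethylcyclohex-1-en-1-yl]-3-methylpenta-2,4-dien-1-yl]triphenylphosphonium bromide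
Conditions: PPh3·HBr, CH2Cl2, 0 °C to rt
Reagents that add atoms: triphenylphosphine hydrobromide [Br-].c1ccc(cc1)[PH+](c1ccccc1)c1ccccc1
Why: Acid-mediated ionisation of the dienylic alcohol and capture of the pentadienyl cation by the phosphine at the primary terminus is the standard formation of a C15 Wittig salt.

Step 12
Reactants: 16 the C15 phosphonium bromide of step 11; 17 (2E,4E,6E)-2,7-dimethylocta-2,4,6-trienedial (3 equiv)
Product: 18 (2E,4E,6E,8E,10E,12E)-13-[(4R,5R)-4,5-bis[(tert-butyldimethylsilyl)oxy]-2,6,6-trimethylcyclohex-1-en-1-yl]-2,7,11-trimethyltrideca-2,4,6,8,10,12-hexaenal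
Conditions: NaOMe, MeOH/CH2Cl2, −10 °C to rt; then I2 (cat.), hexane, rt
Reagents that add atoms: none
Why: Wittig olefination of the semi-stabilised ylide with one formyl group of the dialdehyde used in excess forms C11=C12, and iodine-catalysed equilibration should bring the new double bond to E.

Step 13
Reactants: 8 (5R,6R)-5-[(tert-butyldimethylsilyl)oxy]-6,7-dihydroxy-4,4-dimethylheptan-3-one
Product: 20 (4R)-4-[(1R)-1-[(tert-butyldimethylsilyl)oxy]-2,2-dimethyl-3-oxopentyl]-1,3,2-dioxathiolane 2,2-dioxide, via cyclic sulfite 19 (not isolated)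
Conditions: SOCl2, Et3N, CH2Cl2, 0 °C; then RuCl3·xH2O (cat.), NaIO4, MeCN/H2O, 0 °C
Reagents that add atoms: thionyl chloride O=S(Cl)Cl; sodium periodate [Na+].[O-]I(=O)(=O)=O
Why: Cyclic sulfite formation on the 1,2-diol followed by ruthenium-catalysed oxidation at sulfur is the standard cyclic sulfate synthesis and leaves both carbinol configurations unchanged.

Step 14
Reactants: 20 (4R)-4-[(1R)-1-[(tert-butyldimethylsilyl)oxy]-2,2-dimethyl-3-oxopentyl]-1,3,2-dioxathiolane 2,2-dioxide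
Product: 21 tetrabutylammonium (1R,2R)-2-[(tert-butyldimethylsilyl)oxy]-3,3,5-trimethyl-4-oxocyclohexyl sulfate (both C5 epimers)
Conditions: LiN(SiMe3)2 (1.1 equiv), THF, −78 to 0 °C; then aqueous Bu4NHSO4/CH2Cl2 (ion-pair extraction)
Reagents that add atoms: tetrabutylammonium hydrogen sulfate CCCC[N+](CCCC)(CCCC)CCCC.OS(=O)(=O)[O-]
Why: The base deprotonates the only enolisable position (the CH2 of the ethyl ketone, because C1′ is quaternary) and the enolate carbon C5′ displaces the primary C4′–O bond of the cyclic sulfate in an SN2 step, which closes the ring and leaves the sulfate as the C3′ monoester anion. The closest known reaction type is the opening of 1,2-cyclic sulfates by carbon nucleophiles, run here intramolecularly as an enolate alkylation. The six-membered ring closes in the 6-(enolendo)-exo-tet mode, which the ring-closure rules for enolates allow, whereas attack at the secondary C3′ would be a disfavoured 5-(enolendo) closure at a hindered carbon. C2′ and C3′ are not touched and keep the (R,R) configuration set in steps 1 and 2, so the silyloxy and sulfate groups end up trans; the new C5′ centre forms as a mixture that is erased in step 15. The step needs C- over O-alkylation and substitution over elimination: the lithium counter-ion in THF, the endocyclic enolate geometry and the high SN2 reactivity of the primary cyclic-sulfate carbon at low temperature should secure both, and the monoanionic sulfate that results is no longer a leaving group.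

Step 15
Reactants: 21 tetrabutylammonium (1R,2R)-2-[(tert-butyldimethylsilyl)oxy]-3,3,5-trimethyl-4-oxocyclohexyl sulfate
Product: 22 tetrabutylammonium (1R,6R)-6-[(tert-butyldimethylsilyl)oxy]-3,5,5-trimethyl-4-[(trifluoromethanesulfonyl)oxy]cyclohex-3-en-1-yl sulfate
Conditions: KN(SiMe3)2, PhNTf2, THF, −78 to 0 °C
Reagents that add atoms: N-phenylbis(trifluoromethanesulfonimide) FC(F)(F)S(=O)(=O)N(c1ccccc1)S(=O)(=O)C(F)(F)F
Why: Regiospecific enol triflate formation at the single α-hydrogen gives the C5′=C6′ double bond, and the sulfate monoanion, three carbons from the enolate, is neither eliminated nor displaced.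

Step 16
Reactants: 22 the sulfated enol triflate of step 15; 14 (2E,4E)-3-methyl-5-(tributylstannyl)penta-2,4-dien-1-ol
Product: 23 tetrabutylammonium (1R,6R)-6-[(tert-butyldimethylsilyl)oxy]-4-[(1E,3E)-5-hydroxy-3-methylpenta-1,3-dien-1-yl]-3,5,5-trimethylcyclohex-3-en-1-yl sulfate
Conditions: Pd2(dba)3 (2.5 mol%), AsPh3 (20 mol%), NMP, 60 °C
Reagents that add atoms: none
Why: Stille coupling under neutral conditions forms the C6′–C7′ bond with retention of alkene geometry and should tolerate the sulfate salt.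

Step 17
Reactants: 23 the sulfated C15 alcohol of step 16
Product: 24 (1R,6R)-6-[(tert-butyldimethylsilyl)oxy]-3,5,5-trimethyl-4-[(1E,3E)-3-methyl-5-(triphenylphosphonio)penta-1,3-dien-1-yl]cyclohex-3-en-1-yl sulfate (inner salt)
Conditions: PPh3·HBr (1.05 equiv), CH2Cl2, 0 °C
Reagents that add atoms: triphenylphosphine hydrobromide [Br-].c1ccc(cc1)[PH+](c1ccccc1)c1ccccc1
Why: Standard C15 Wittig salt formation from the dienylic alcohol, in which the weakly acidic phosphonium bromide should not protonate the sulfate monoester anion, so that this ends as the counter-ion of an inner salt.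

Step 18
Reactants: 24 the C15 phosphonium sulfate inner salt of step 17; 18 the C25 aldehyde of step 12
Product: 25 sodium salt of (2R,3R,2′R,3′R)-2,3,2′-tris-O-(tert-butyldimethylsilyl)-β,β-carotene-2,3,2′,3′-tetrol 3′-(hydrogen sulfate)
Conditions: NaOMe, CH2Cl2/MeOH, 0 °C to rt; then EtOH, 70 °C, dark
Reagents that add atoms: sodium methoxide [Na+].[O-]C
Why: Wittig olefination joins the two halves at C11′=C12′, and thermal equilibration should convert the new double bond to the all-E polyene.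

Step 19
Reactants: 25 the tris-silylated C40 sulfate sodium salt of step 18
Product: 26 (2R,3R,2′R,3′R)-β,β-carotene-2,3,2′,3′-tetrol 3′-(hydrogen sulfate), CNP0229621.3
Conditions: Bu4NF, AcOH, THF, 45 °C, dark; then cold aqueous H3PO4 (pH 3), extraction
Reagents that add atoms: none
Why: Fluoride-mediated cleavage of the three silyl ethers under acetic acid buffering is tolerated by the polyene and by the base-stable sulfate monoester, and mild protonation releases the hydrogen sulfate as drawn.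

**Compound list**

1 | isobutyronitrile | CC(C)C#N | starting material
2 | methyl (4R)-2,2-dimethyl-1,3-dioxolane-4-carboxylate | CC1(C)OC[C@@H](O1)C(=O)OC | starting material
3 | 3-[(4R)-2,2-dimethyl-1,3-dioxolan-4-yl]-2,2-dimethyl-3-oxopropanenitrile | CC1(C)OC[C@@H](O1)C(=O)C(C)(C)C#N | intermediate
4 | (3R)-3-[(4R)-2,2-dimethyl-1,3-dioxolan-4-yl]-3-hydroxy-2,2-dimethylpropanenitrile | CC1(C)OC[C@@H](O1)[C@H](O)C(C)(C)C#N | intermediate
5 | (3R)-3-[(tert-butyldimethylsilyl)oxy]-3-[(4R)-2,2-dimethyl-1,3-dioxolan-4-yl]-2,2-dimethylpropanenitrile | CC1(C)OC[C@@H](O1)[C@H](O[Si](C)(C)C(C)(C)C)C(C)(C)C#N | intermediate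
6 | (5R)-5-[(tert-butyldimethylsilyl)oxy]-5-[(4R)-2,2-dimethyl-1,3-dioxolan-4-yl]-4,4-dimethylpentan-3-imine | CC1(C)OC[C@@H](O1)[C@H](O[Si](C)(C)C(C)(C)C)C(C)(C)C(=N)CC | intermediate (not isolated)
7 | (5R)-5-[(tert-butyldimethylsilyl)oxy]-5-[(4R)-2,2-dimethyl-1,3-dioxolan-4-yl]-4,4-dimethylpentan-3-one | CC1(C)OC[C@@H](O1)[C@H](O[Si](C)(C)C(C)(C)C)C(C)(C)C(=O)CC | intermediate (not isolated)
8 | (5R,6R)-5-[(tert-butyldimethylsilyl)oxy]-6,7-dihydroxy-4,4-dimethylheptan-3-one | OC[C@@H](O)[C@H](O[Si](C)(C)C(C)(C)C)C(C)(C)C(=O)CC | intermediate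
9 | (2R,3R)-3-[(tert-butyldimethylsilyl)oxy]-2-hydroxy-4,4-dimethyl-5-oxoheptyl 4-methylbenzenesulfonate | Cc1ccc(cc1)S(=O)(=O)OC[C@@H](O)[C@H](O[Si](C)(C)C(C)(C)C)C(C)(C)C(=O)CC | intermediate
10 | (2R,3R)-2,3-bis[(tert-butyldimethylsilyl)oxy]-4,4-dimethyl-5-oxoheptyl 4-methylbenzenesulfonate | Cc1ccc(cc1)S(=O)(=O)OC[C@@H](O[Si](C)(C)C(C)(C)C)[C@H](O[Si](C)(C)C(C)(C)C)C(C)(C)C(=O)CC | intermediate
11 | (3R,4R)-3,4-bis[(tert-butyldimethylsilyl)oxy]-2,2,6-trimethylcyclohexan-1-one (C6 epimers) | CC1C[C@@H](O[Si](C)(C)C(C)(C)C)[C@H](O[Si](C)(C)C(C)(C)C)C(C)(C)C1=O | intermediate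
12 | (4R,5R)-4,5-bis[(tert-butyldimethylsilyl)oxy]-2,6,6-trimethylcyclohex-1-en-1-yl trifluoromethanesulfonate | FC(F)(F)S(=O)(=O)OC1=C(C)C[C@@H](O[Si](C)(C)C(C)(C)C)[C@H](O[Si](C)(C)C(C)(C)C)C1(C)C | intermediate
13 | (E)-3-methylpent-2-en-4-yn-1-ol | OC/C=C(C)/C#C | starting material
14 | (2E,4E)-3-methyl-5-(tributylstannyl)penta-2,4-dien-1-ol | CCCC[Sn](CCCC)(CCCC)/C=C/C(C)=C/CO | intermediate
15 | (2E,4E)-5-[(4R,5R)-4,5-bis[(tert-butyldimethylsilyl)oxy]-2,6,6-trimethylcyclohex-1-en-1-yl]-3-methylpenta-2,4-dien-1-ol | OC/C=C(C)/C=C/C1=C(C)C[C@@H](O[Si](C)(C)C(C)(C)C)[C@H](O[Si](C)(C)C(C)(C)C)C1(C)C | intermediate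
16 | [(2E,4E)-5-[(4R,5R)-4,5-bis[(tert-butyldimethylsilyl)oxy]-2,6,6-trimethylcyclohex-1-en-1-yl]-3-methylpenta-2,4-dien-1-yl]triphenylphosphonium bromide | [Br-].c1ccccc1[P+](c1ccccc1)(c1ccccc1)C/C=C(C)/C=C/C1=C(C)C[C@@H](O[Si](C)(C)C(C)(C)C)[C@H](O[Si](C)(C)C(C)(C)C)C1(C)C | intermediate
17 | (2E,4E,6E)-2,7-dimethylocta-2,4,6-trienedial | O=C/C(C)=C/C=C/C=C(C)/C=O | starting material
18 | (2E,4E,6E,8E,10E,12E)-13-[(4R,5R)-4,5-bis[(tert-butyldimethylsilyl)oxy]-2,6,6-trimethylcyclohex-1-en-1-yl]-2,7,11-trimethyltrideca-2,4,6,8,10,12-hexaenal | O=C/C(C)=C/C=C/C=C(C)/C=C/C=C(C)/C=C/C1=C(C)C[C@@H](O[Si](C)(C)C(C)(C)C)[C@H](O[Si](C)(C)C(C)(C)C)C1(C)C | intermediate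
19 | (4R)-4-[(1R)-1-[(tert-butyldimethylsilyl)oxy]-2,2-dimethyl-3-oxopentyl]-1,3,2-dioxathiolane 2-oxide (sulfur epimers) | O=S1OC[C@@H](O1)[C@H](O[Si](C)(C)C(C)(C)C)C(C)(C)C(=O)CC | intermediate (not isolated)
20 | (4R)-4-[(1R)-1-[(tert-butyldimethylsilyl)oxy]-2,2-dimethyl-3-oxopentyl]-1,3,2-dioxathiolane 2,2-dioxide | O=S1(=O)OC[C@@H](O1)[C@H](O[Si](C)(C)C(C)(C)C)C(C)(C)C(=O)CC | intermediate
21 | tetrabutylammonium (1R,2R)-2-[(tert-butyldimethylsilyl)oxy]-3,3,5-trimethyl-4-oxocyclohexyl sulfate (C5 epimers) | CCCC[N+](CCCC)(CCCC)CCCC.CC1C[C@@H](OS(=O)(=O)[O-])[C@H](O[Si](C)(C)C(C)(C)C)C(C)(C)C1=O | intermediate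
22 | tetrabutylammonium (1R,6R)-6-[(tert-butyldimethylsilyl)oxy]-3,5,5-trimethyl-4-[(trifluoromethanesulfonyl)oxy]cyclohex-3-en-1-yl sulfate | CCCC[N+](CCCC)(CCCC)CCCC.FC(F)(F)S(=O)(=O)OC1=C(C)C[C@@H](OS(=O)(=O)[O-])[C@H](O[Si](C)(C)C(C)(C)C)C1(C)C | intermediate
23 | tetrabutylammonium (1R,6R)-6-[(tert-butyldimethylsilyl)oxy]-4-[(1E,3E)-5-hydroxy-3-methylpenta-1,3-dien-1-yl]-3,5,5-trimethylcyclohex-3-en-1-yl sulfate | CCCC[N+](CCCC)(CCCC)CCCC.OC/C=C(C)/C=C/C1=C(C)C[C@@H](OS(=O)(=O)[O-])[C@H](O[Si](C)(C)C(C)(C)C)C1(C)C | intermediate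
24 | (1R,6R)-6-[(tert-butyldimethylsilyl)oxy]-3,5,5-trimethyl-4-[(1E,3E)-3-methyl-5-(triphenylphosphonio)penta-1,3-dien-1-yl]cyclohex-3-en-1-yl sulfate (inner salt) | c1ccccc1[P+](c1ccccc1)(c1ccccc1)C/C=C(C)/C=C/C1=C(C)C[C@@H](OS(=O)(=O)[O-])[C@H](O[Si](C)(C)C(C)(C)C)C1(C)C | intermediate
25 | sodium salt of (2R,3R,2′R,3′R)-2,3,2′-tris-O-(tert-butyldimethylsilyl)-β,β-carotene-2,3,2′,3′-tetrol 3′-(hydrogen sulfate) | [Na+].CC1=C(/C=C/C(C)=C/C=C/C(C)=C/C=C/C=C(C)/C=C/C=C(C)/C=C/C2=C(C)C[C@@H](OS(=O)(=O)[O-])[C@H](O[Si](C)(C)C(C)(C)C)C2(C)C)C(C)(C)[C@@H](O[Si](C)(C)C(C)(C)C)[C@H](O[Si](C)(C)C(C)(C)C)C1 | intermediate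
26 | (2R,3R,2′R,3′R)-β,β-carotene-2,3,2′,3′-tetrol 3′-(hydrogen sulfate), CNP0229621.3 | CC1=C(/C=C/C(C)=C/C=C/C(C)=C/C=C/C=C(C)/C=C/C=C(C)/C=C/C2=C(C)C[C@@H](OS(=O)(=O)O)[C@H](O)C2(C)C)C(C)(C)[C@@H](O)[C@H](O)C1 | target

**Step count.** Total: 19 steps. Longest linear sequence: 13 steps (steps 1–8, 10–12, 18, 19).

**Steps most likely to fail**

Step 14 (key step). The enolate may alkylate on oxygen to give a cyclic enol ether, or the base may trigger elimination within the cyclic sulfate, in place of the C-alkylation. The fallback separates ring closure and sulfation; it sets out from 9 and returns at 21. Tosylate 9 would be protected with TESOTf and 2,6-lutidine as the triethylsilyl ether tosylate F1, which would be cyclised with LiN(SiMe3)2 exactly as in step 7 to the differentially silylated ring ketone F2. The less hindered triethylsilyl ether would then be removed selectively with PPTS in MeOH at 0 °C to give the hydroxy ketone F3, which would be sulfated at its only free hydroxyl with SO3·pyridine in DMF/pyridine and extracted with Bu4NHSO4 to give 21.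

Step 17. The acidic ionisation of the dienylic alcohol may be accompanied by solvolysis of the sulfate monoester, or the inner salt may fail to separate cleanly. The fallback reverses the polarity of the last olefination so that the sulfated half never meets acid; it sets out from 23 and 18 and returns at 25. Alcohol 23 would be oxidised with MnO2 (CH2Cl2, rt) to the sulfated C15 aldehyde F4. In parallel, aldehyde 18 would be reduced with NaBH4 (MeOH, 0 °C) to the C25 alcohol F5 and converted with PPh3·HBr into the C25 phosphonium bromide F6. Wittig reaction of F6 with F4 (NaOMe, CH2Cl2/MeOH), followed by thermal equilibration and a brine wash, would give 25.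

Step 1. The newly formed α-alkoxy ketone may be enolised by unreacted nitrile anion or by methoxide, which would epimerise the future C3 or open the acetonide by β-elimination. The fallback forms the ketone without base; it sets out from 2 and returns at 3. Ester 2 would be reduced with iBu2AlH (CH2Cl2, −78 °C) to (R)-glyceraldehyde acetonide F7, to which lithiated 1 would be added at −78 °C to give the β-hydroxy nitrile F8 as a mixture at the carbinol carbon. Oxidation with Dess–Martin periodinane (CH2Cl2, rt) would give 3, and step 2 then sets the carbinol configuration as before.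

**Further compounds**

F1 | step 14 | (2R,3R)-3-[(tert-butyldimethylsilyl)oxy]-4,4-dimethyl-5-oxo-2-[(triethylsilyl)oxy]heptyl 4-methylbenzenesulfonate | Cc1ccc(cc1)S(=O)(=O)OC[C@@H](O[Si](CC)(CC)CC)[C@H](O[Si](C)(C)C(C)(C)C)C(C)(C)C(=O)CC
F2 | step 14 | (3R,4R)-3-[(tert-butyldimethylsilyl)oxy]-2,2,6-trimethyl-4-[(triethylsilyl)oxy]cyclohexan-1-one (C6 epimers) | CC1C[C@@H](O[Si](CC)(CC)CC)[C@H](O[Si](C)(C)C(C)(C)C)C(C)(C)C1=O
F3 | step 14 | (3R,4R)-3-[(tert-butyldimethylsilyl)oxy]-4-hydroxy-2,2,6-trimethylcyclohexan-1-one (C6 epimers) | CC1C[C@@H](O)[C@H](O[Si](C)(C)C(C)(C)C)C(C)(C)C1=O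
F4 | step 17 | tetrabutylammonium (1R,6R)-6-[(tert-butyldimethylsilyl)oxy]-3,5,5-trimethyl-4-[(1E,3E)-3-methyl-5-oxopenta-1,3-dien-1-yl]cyclohex-3-en-1-yl sulfate | CCCC[N+](CCCC)(CCCC)CCCC.O=C/C=C(C)/C=C/C1=C(C)C[C@@H](OS(=O)(=O)[O-])[C@H](O[Si](C)(C)C(C)(C)C)C1(C)C
F5 | step 17 | (2E,4E,6E,8E,10E,12E)-13-[(4R,5R)-4,5-bis[(tert-butyldimethylsilyl)oxy]-2,6,6-trimethylcyclohex-1-en-1-yl]-2,7,11-trimethyltrideca-2,4,6,8,10,12-hexaen-1-ol | OC/C(C)=C/C=C/C=C(C)/C=C/C=C(C)/C=C/C1=C(C)C[C@@H](O[Si](C)(C)C(C)(C)C)[C@H](O[Si](C)(C)C(C)(C)C)C1(C)C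
F6 | step 17 | [(2E,4E,6E,8E,10E,12E)-13-[(4R,5R)-4,5-bis[(tert-butyldimethylsilyl)oxy]-2,6,6-trimethylcyclohex-1-en-1-yl]-2,7,11-trimethyltrideca-2,4,6,8,10,12-hexaen-1-yl]triphenylphosphonium bromide | [Br-].c1ccccc1[P+](c1ccccc1)(c1ccccc1)C/C(C)=C/C=C/C=C(C)/C=C/C=C(C)/C=C/C1=C(C)C[C@@H](O[Si](C)(C)C(C)(C)C)[C@H](O[Si](C)(C)C(C)(C)C)C1(C)C
F7 | step 1 | (4R)-2,2-dimethyl-1,3-dioxolane-4-carbaldehyde | CC1(C)OC[C@@H](O1)C=O
F8 | step 1 | (3RS)-3-[(4R)-2,2-dimethyl-1,3-dioxolan-4-yl]-3-hydroxy-2,2-dimethylpropanenitrile | CC1(C)OC[C@@H](O1)C(O)C(C)(C)C#N
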